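A small charge, 0.80 M of starting material with 1.60 M of partner, stands in each of the four flasks, and the question is how much target stands in each at the end.

| flask | starting material | partner | temperature | remark | time |
|---|---|---|---|---|---|
| grey | 1.1 M | 1.6 M | −30 °C | run made earlier |  |
| amber | 1.8 M | 1.6 M | 5 °C | run made earlier |  |
| green | 0.80 M | 2.4 M | −30 °C | run made earlier |  |
| north-west | 0.80 M | 1.60 M | −25 °C |  | 2.5 h |
| west | 0.80 M | 1.60 M | 35 °C |  | 2.5 h |
| north | 0.80 M | 1.60 M |  | at 35 °C until 80 min, from then on at −25 °C | 2.5 h |
| south-east | 0.80 M | 1.60 M | 5 °C |  | 2.5 h |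

| run | time / min | target / % | starting material / % |
|---|---|---|---|
| grey | 10.0 | 0 | 99.8 |
| grey | 15.0 | 0.2 | 99.4 |
| grey | 20.0 | 0.1 | 99.2 |
| grey | 30.0 | 0.4 | 99.6 |
| grey | 50.0 | 0.7 | 98.5 |
| grey | 80.0 | 1.7 | 97.5 |
| grey | 120 | 1.6 | 95.9 |
| amber | 1.33 | 1.6 | 95.4 |
| amber | 5.00 | 5.1 | 84.1 |
| amber | 6.00 | 5.9 | 80.8 |
| amber | 12.0 | 9.6 | 67.6 |
| amber | 20.0 | 12.4 | 53.4 |
| amber | 25.0 | 13.8 | 47.3 |
| green | 10.0 | 0.9 | 99.7 |
| green | 30.0 | 1.0 | 98.8 |
| green | 60.0 | 1.4 | 97.4 |
| green | 80.0 | 2.1 | 97.1 |
| green | 120 | 2.8 | 95.5 |

(readings scatter by 0.3 percentage points)

- the flask that comes out highest in amount of target, in percent of the starting material charged, or "all alike" when all lie within 1.5 percentage points (north-west / west / north / south-east / all alike)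
- target at the end, in percent of the starting material charged, north-west
- target at the end, in percent of the starting material charged, west
- target at the end, in percent of the starting material charged, north
- target at the end, in percent of the starting material charged, south-east



The green run, with 2.4 M of partner, shows 2.8% of target at 120 min, and the grey run, with 1.6 M, shows 1.6% at 120 min, so target is taken to form in proportion to partner as well as to starting material. Target gained per minute, divided by the starting material present, is then a pseudo-first-order constant that follows the partner, which no reading shows directly. In the amber run at 5 °C this constant is 0.0111 min⁻¹ over the first 5.00 min and 0.00562 min⁻¹ between 12.0 min and 25.0 min, about half. Target in the amber run at 25.0 min reads 0.248 M, which took up that much of the 1.6 M of partner, a share of 15.5%, less than the 49.4% the constant lost, so partner is taken to leave by another path as well. The spacing of the two intervals gives 23.6 min. This time, in which partner in the amber run falls by a factor e, is the partner lifetime. The same run gives starting material a lifetime of 33.4 min, kept here for want of a better figure although amber was charged with more starting material than the new flasks.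

My own curve for south-east, also at 5 °C with the same partner charge, starts at a slope of 0.0123 min⁻¹ of the charge. Both lifetimes act on that slope and their rates add, so it decays with a combined lifetime of 13.8 min, shorter than either. The knee lies there, at 10.7% of target. The level is slope times combined lifetime, 17.0%, and 2.5 h holds 10.9 combined lifetimes. The partner lifetime is read from the amber run at 5 °C, and west at 35 °C lies far from that temperature, so I put west and north near this level as a guess, not as a reckoning.

The forecast names north as highest, with 34.5% there, 34% in west, 33% in south-east and 4.1% in north-west, favouring north “as protection against any slow target decay”. Its south-east figure is twice my level.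

South-east comes out highest at 18.2%, with west at 10.6%, north at 10.6% and north-west at 4.66%.

    starting material + partner → target (k = 0.470 L mol⁻¹ h⁻¹, Ea = 69.0 kJ mol⁻¹)
    starting material → side product (k = 1.00 h⁻¹, Ea = 83.0 kJ mol⁻¹)
    partner → decomposed reagent (k = 2.00 h⁻¹, Ea = 84.0 kJ mol⁻¹)
    target ⇌ isomer of the product (K = 0.620, k = 0.0320 h⁻¹, Ea = 100 kJ mol⁻¹, ΔH = −44.0 kJ mol⁻¹)
    2 starting material → homo dimer (k = 0.140 L mol⁻¹ h⁻¹, Ea = 72.0 kJ mol⁻¹)
    (constants at 5 °C)

In south-east at 0.317 h, partner goes to decomposed reagent 9.1 times as fast as into target, and the time of that flask holds 6.36 partner lifetimes as read from amber, with 0.52% of the partner left at 2.50 h. In the neighbour flask, south-east repeated at −10 °C, the 47% of partner left amounts to 0.755 partner lifetimes of that flask's own, and its target stands at 18.0%.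

(The runs are calculated with made-up constants; scatter was added.)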